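**Retrosynthetic overview**

1. Feature: ring B (O1, B2, B3, B3a, B7a) carries oxygen on B7a and B7 and carbon on B5. This is a 2-alkoxy-1,4-benzoquinone whose second carbonyl oxygen (B5–OH) later becomes the carbon handle; B2–B3 with both aryl groups is the double bond of protected resveratrol.
2. Target ⇒ carbinol 27 (hydrogenolysis, C2(A)–O closure; the suffix (A) marks locants of the dihydrobenzofuran on ring A, the one bonded to ring T) ⇒ aldehyde 26 ⇒ nitroalkane 24 ⇒ ring B boronate 7 + nitroalkene 23 (conjugate arylation forms C3(A)–B5).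
3. 23 ⇒ ring T bromide 21 ⇒ acetal 20 (aryl transfer sets T2) ⇒ carbinol 18 (reduction sets T5) ⇒ Weinreb amide 16 ⇒ ester 10 + carbonate 14 (allylic alkylation forms T3–T4).
4. 7 ⇒ triflate 6 ⇒ phenol 5 ⇒ quinone 4 + stilbene 2 (formal [3+2] annulation forms B3a–B3 and B2–O1).
5. Ring order: ring B (step 3), ring T (steps 14–15), furan ring on ring A (step 20).

Key step: step 3

**Remarks and assumptions**

- The route is planned for the structure exactly as the SMILES gives it: ring A furan 2S,3S (trans); ring B 2R,3R (trans); ring T T2 S, T3 R, T4 S, T5 R (T2/T3 trans, T3/T4 cis, T4/T5 trans).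
- Labels: the ring A dihydrobenzofuran carries the usual benzofuran locants with the suffix (A): O1(A), C2(A), C3(A), C3a(A), C4(A) to C7a(A). Ring T is O, T2 (4-oxyphenyl, next to T3), T3 (3,5-dioxyphenyl), T4 (bound to C4(A)), T5 (4-oxyphenyl). "Ring B aryl" is the dihydrobenzofuran-5-yl group of 5–7.
- Benzyl ethers are carried on every phenol so that the last step is a hydrogenolysis; Lewis-acid dealkylation would open the benzylic ethers of rings A, B and T.
- The benzylated building blocks 3, 8 and 11, 4-(benzyloxy)phenylmagnesium bromide and potassium [4-(benzyloxy)phenyl]trifluoroborate are taken as purchasable.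
- The enantiomer named for each chiral catalyst in steps 3, 11 and 17 is the one expected from the accepted model of its reaction class. If the sense on these substrates is the opposite, the antipode is used; the route does not change.

**Route**

Step 1
Reactants: 1 resveratrol
Product: 2 (E)-3,4',5-tris(benzyloxy)stilbene
Conditions: BnBr, K2CO3, DMF, 60 °C
Reagents that add atoms: benzyl bromide BrCc1ccccc1
Why: Williamson ether synthesis on the three phenols, which leaves the E double bond untouched.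

Step 2
Reactants: 3 2-(benzyloxy)phenol
Product: 4 2-(benzyloxy)-1,4-benzoquinone
Conditions: ON(SO3K)2, KH2PO4 buffer, H2O/acetone, 0 °C to rt
Reagents that add atoms: potassium nitrosodisulfonate [K+].[K+].[O]N(S(=O)(=O)[O-])S(=O)(=O)[O-]
Why: Teuber oxidation of a phenol with a free para position should give the para-quinone with the benzyloxy group next to one carbonyl.

Step 3
Reactants: 2 (E)-3,4',5-tris(benzyloxy)stilbene; 4 2-(benzyloxy)-1,4-benzoquinone
Product: 5 (2R,3R)-7-(benzyloxy)-2-[4-(benzyloxy)phenyl]-3-[3,5-bis(benzyloxy)phenyl]-2,3-dihydro-1-benzofuran-5-ol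
Conditions: (R)-3,3'-bis(2,4,6-triisopropylphenyl)-1,1'-binaphthyl-2,2'-diyl N-triflylphosphoramide (10 mol %), 4 Å MS, toluene/CH2Cl2, −60 to −40 °C
Reagents that add atoms: none
Why: Proposed new method: the Brønsted acid protonates the carbonyl of 4 that is conjugated with the benzyloxy group (the more basic, vinylogous-ester oxygen), the ring CH β to it and next to the other carbonyl is attacked by the stilbene carbon that carries the 3,5-bis(benzyloxy)phenyl group, and after tautomerisation to the hydroquinone the oxygen next to the benzyloxy-bearing carbon captures the 4-benzyloxybenzyl cation, so that B3a–B3 and then B2–O1 form without change of oxidation level. The closest known reaction type is the acid-promoted formal [3+2] cycloaddition of 2-alkoxy-1,4-benzoquinones with styrenes and propenylarenes, for which chiral titanium TADDOLate and chiral phosphoric acid versions exist; the stilbene partner and attack at the CH remote from the alkoxy group go beyond it. Ring B closes by 5-exo-type C–O bond formation of the phenolic oxygen onto the benzylic cation. B3 is set in the C–C bond formation by the chiral phosphoramide anion, which is hydrogen-bonded to the quinone and shields one of its faces, and B2 is set in the ring closure trans to the B3 aryl group. The step needs attack at quinone C6 and not at C5 or C3, which monodentate protonation (no chelate with the benzyloxy oxygen) should secure, and the right stilbene polarity, which the better cation stabilisation by the 4-benzyloxyphenyl group than by the 3,5-dioxygenated ring should secure.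

Step 4
Reactants: 5 ring B phenol
Product: 6 (2R,3R)-7-(benzyloxy)-2-[4-(benzyloxy)phenyl]-3-[3,5-bis(benzyloxy)phenyl]-2,3-dihydro-1-benzofuran-5-yl trifluoromethanesulfonate
Conditions: Tf2O, pyridine, CH2Cl2, 0 °C
Reagents that add atoms: trifluoromethanesulfonic anhydride O=S(=O)(OS(=O)(=O)C(F)(F)F)C(F)(F)F
Why: O-sulfonylation of the phenol turns B5–O into a leaving group without touching B2 or B3.

Step 5
Reactants: 6 ring B triflate
Product: 7 2-{(2R,3R)-7-(benzyloxy)-2-[4-(benzyloxy)phenyl]-3-[3,5-bis(benzyloxy)phenyl]-2,3-dihydro-1-benzofuran-5-yl}-4,4,5,5-tetramethyl-1,3,2-dioxaborolane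
Conditions: B2pin2, PdCl2(dppf), KOAc, dioxane, 85 °C
Reagents that add atoms: bis(pinacolato)diboron CC1(C)OB(B2OC(C)(C)C(C)(C)O2)OC1(C)C
Why: Miyaura borylation of the aryl triflate, with the weak base KOAc to prevent biaryl coupling.

Step 6
Reactants: 8 3,5-bis(benzyloxy)phenylacetic acid
Product: 9 [3,5-bis(benzyloxy)-2-bromophenyl]acetic acid
Conditions: N-bromosuccinimide, MeCN, 0 °C
Reagents that add atoms: N-bromosuccinimide BrN1C(=O)CCC1=O
Why: electrophilic aromatic bromination should go para to one benzyloxy group and ortho to the side chain, because the position between the two ether groups is more hindered.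

Step 7
Reactants: 9 bromo acid
Product: 10 pentafluorophenyl [3,5-bis(benzyloxy)-2-bromophenyl]acetate
Conditions: C6F5OH, N,N'-dicyclohexylcarbodiimide, CH2Cl2, 0 °C to rt
Reagents that add atoms: pentafluorophenol Oc1c(F)c(F)c(F)c(F)c1F
Why: carbodiimide esterification gives the activated aryl ester that isothiourea catalysis needs.

Step 8
Reactants: 11 3,5-bis(benzyloxy)benzaldehyde
Product: 12 ethyl (E)-3-[3,5-bis(benzyloxy)phenyl]prop-2-enoate
Conditions: (EtO)2P(O)CH2CO2Et, NaH, THF, 0 °C to rt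
Reagents that add atoms: triethyl phosphonoacetate CCOC(=O)CP(=O)(OCC)OCC
Why: Horner–Wadsworth–Emmons olefination with a stabilised phosphonate is E-selective.

Step 9
Reactants: 12 cinnamate
Product: 13 (E)-3-[3,5-bis(benzyloxy)phenyl]prop-2-en-1-ol
Conditions: i-Bu2AlH, CH2Cl2, −78 °C; potassium sodium tartrate (aq) work-up
Reagents that add atoms: none
Why: 1,2-reduction of the enoate by diisobutylaluminium hydride gives the allylic alcohol with the alkene geometry kept.

Step 10
Reactants: 13 cinnamyl alcohol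
Product: 14 tert-butyl (E)-3-[3,5-bis(benzyloxy)phenyl]prop-2-en-1-yl carbonate
Conditions: Boc2O, n-Bu4NHSO4 (cat.), NaOH (aq), CH2Cl2, 0 °C to rt
Reagents that add atoms: di-tert-butyl dicarbonate CC(C)(C)OC(=O)OC(=O)OC(C)(C)C
Why: O-acylation under phase-transfer conditions gives the linear allylic carbonate used in iridium-catalysed allylic substitution.

Step 11
Reactants: 10 pentafluorophenyl ester; 14 allylic carbonate
Product: 16 (2S,3R)-N-methoxy-N-methyl-2-[3,5-bis(benzyloxy)-2-bromophenyl]-3-[3,5-bis(benzyloxy)phenyl]pent-4-enamide, via pentafluorophenyl ester 15 (not isolated)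
Conditions: [Ir(cod)Cl]2 (2 mol %) with the phosphoramidite from (S)-BINOL and bis[(S)-1-phenylethyl]amine (preformed cyclometalated complex), (S)-benzotetramisole [(S)-2-phenyl-2,3-dihydroimidazo[2,1-b][1,3]benzothiazole] (10 mol %), THF, rt; then MeNH(OMe)·HCl, i-Pr2NEt
Reagents that add atoms: N,O-dimethylhydroxylamine hydrochloride CNOC.Cl
Why: cooperative isothiourea/iridium allylic alkylation, in which the C1-ammonium enolate of 10 attacks the substituted terminus of the π-allyl iridium complex from 14, the isothiourea setting T4 and the iridium ligand setting T3 independently (pairing chosen for the 2S,3R isomer, aryl groups anti in the extended chain and so cis on ring T), followed by aminolysis of the turned-over ester 15.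

Step 12
Reactants: 16 Weinreb amide
Product: 17 (2S,3R)-1-[4-(benzyloxy)phenyl]-2-[3,5-bis(benzyloxy)-2-bromophenyl]-3-[3,5-bis(benzyloxy)phenyl]pent-4-en-1-one
Conditions: 4-BnOC6H4MgBr, THF, −78 to 0 °C
Reagents that add atoms: 4-(benzyloxy)phenylmagnesium bromide Br[Mg]c1ccc(OCc2ccccc2)cc1
Why: Weinreb ketone synthesis, whose chelated tetrahedral intermediate prevents over-addition and keeps the acidic T4–H out of an enolisable ketone until work-up.

Step 13
Reactants: 17 ketone
Product: 18 (1R,2S,3R)-1-[4-(benzyloxy)phenyl]-2-[3,5-bis(benzyloxy)-2-bromophenyl]-3-[3,5-bis(benzyloxy)phenyl]pent-4-en-1-ol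
Conditions: 1-methyl-3,3-diphenyltetrahydro-1H,3H-pyrrolo[1,2-c][1,3,2]oxazaborole (0.5 equiv, enantiomer giving (1R,2S,3R)-18), BH3·SMe2, THF, −20 °C
Reagents that add atoms: none
Why: Corey–Bakshi–Shibata reduction of the aryl ketone, with the aryl group as the large substituent, should set T5 as R under reagent control by the chosen enantiomer.

Step 14
Reactants: 18 homoallylic alcohol
Product: 20 (3R,4S,5R)-5-[4-(benzyloxy)phenyl]-3-[3,5-bis(benzyloxy)phenyl]-4-[3,5-bis(benzyloxy)-2-bromophenyl]-2-methoxyoxolane (both anomers), via lactol 19 (not isolated)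
Conditions: O3, CH2Cl2/MeOH, −78 °C; Me2S; then pyridinium p-toluenesulfonate (cat.), rt
Reagents that add atoms: methanol CO
Why: ozonolysis of the terminal alkene gives the aldehyde, which the T5 hydroxyl traps as a five-membered lactol (ring T closed by 5-exo addition to the carbonyl) that acid-catalysed acetalisation turns into the methyl acetal.

Step 15
Reactants: 20 methyl acetal
Product: 21 (2S,3R,4S,5R)-2,5-bis[4-(benzyloxy)phenyl]-3-[3,5-bis(benzyloxy)phenyl]-4-[3,5-bis(benzyloxy)-2-bromophenyl]oxolane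
Conditions: 4-BnOC6H4BF3K, BF3·OEt2, CH2Cl2/MeCN, −40 to 0 °C
Reagents that add atoms: potassium [4-(benzyloxy)phenyl]trifluoroborate [K+].F[B-](F)(F)c1ccc(OCc2ccccc2)cc1
Why: Lewis-acid substitution of the cyclic acetal through its oxocarbenium ion by aryl transfer from boron, the aryl group entering anti to the T3 aryl group (T2 trans to T3), while the neighbouring arenes could reach the ring cation only by forming a bridged ring.

Step 16
Reactants: 21 ring T bromide
Product: 23 nitroalkene: oxolane 21 with (E)-2-nitroethenyl in place of Br, via aryllithium 22 (not isolated)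
Conditions: t-BuLi (2.1 equiv), THF, −78 °C; then Me2NCH=CHNO2; 1 M HCl work-up
Reagents that add atoms: (E)-N,N-dimethyl-2-nitroethenamine CN(C)/C=C/[N+](=O)[O-]
Why: bromine–lithium exchange followed by addition of the aryllithium to the amine-bearing carbon of the push–pull nitroenamine and loss of dimethylamine on acidification (addition–elimination nitroolefination) gives the E nitroalkene.

Step 17
Reactants: 23 nitroalkene; 7 ring B boronate
Product: 24 nitroalkane: oxolane 21 with (1S)-2-nitro-1-(ring B aryl)ethyl in place of Br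
Conditions: [RhCl(C2H4)2]2 (3 mol %), (R,R)-2,5-diphenylbicyclo[2.2.2]octa-2,5-diene (6.6 mol %), KOH (aq), dioxane/H2O, 50 °C
Reagents that add atoms: none
Why: Hayashi–Miyaura rhodium-catalysed asymmetric conjugate addition of the arylboronate to the nitroalkene forms the C3(A)–B5 bond, the chiral diene choosing the alkene face so that C3(A) is S.

Step 18
Reactants: 24 nitroalkane
Product: 26 aldehyde: oxolane 21 with (1S)-2-oxo-1-(ring B aryl)ethyl in place of Br, via sodium nitronate 25 (not isolated)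
Conditions: NaOMe (1.05 equiv), MeOH/CH2Cl2, 0 °C; then O3, −78 °C; N2 purge; pH 7 buffer
Reagents that add atoms: ozone [O-][O+]=O
Why: Nef reaction by ozonolysis of the nitronate, which cleaves only the C=N bond at low temperature and so should leave C3(A) and the electron-rich arenes untouched.

Step 19
Reactants: 26 aldehyde
Product: 27 carbinol: oxolane 21 with (1S)-2-[4-(benzyloxy)phenyl]-2-hydroxy-1-(ring B aryl)ethyl in place of Br (both epimers at C2(A))
Conditions: 4-BnOC6H4MgBr, CeCl3 (anhydrous), THF, −78 °C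
Reagents that add atoms: 4-(benzyloxy)phenylmagnesium bromide Br[Mg]c1ccc(OCc2ccccc2)cc1
Why: Imamoto organocerium 1,2-addition to the enolisable diarylacetaldehyde should beat deprotonation at C3(A); the configuration at C2(A) is not needed because it is reset in step 20.

Step 20
Reactants: 27 carbinol
Product: 29 target, via polyphenol carbinol 28 (not isolated)
Conditions: H2 (1 atm), Pd/C, THF/EtOAc, rt; filter; then pyridinium p-toluenesulfonate (cat.), THF, rt
Reagents that add atoms: none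
Why: hydrogenolysis of the eleven benzyl ethers followed by acid-catalysed cycloetherification, in which the 4-hydroxybenzylic carbinol ionises (para-quinone methide) and the phenol on C7a(A) closes the furan ring by 5-exo attack, C2(A) being set trans to the aryl group on C3(A) (S).

**Compound list**

1 | resveratrol | Oc1ccc(/C=C/c2cc(O)cc(O)c2)cc1 | starting material
2 | (E)-3,4',5-tris(benzyloxy)stilbene | c1ccc(COc2ccc(/C=C/c3cc(OCc4ccccc4)cc(OCc4ccccc4)c3)cc2)cc1 | intermediate
3 | 2-(benzyloxy)phenol | Oc1ccccc1OCc1ccccc1 | starting material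
4 | 2-(benzyloxy)-1,4-benzoquinone | O=C1C=CC(=O)C(OCc2ccccc2)=C1 | intermediate
5 | (2R,3R)-7-(benzyloxy)-2-[4-(benzyloxy)phenyl]-3-[3,5-bis(benzyloxy)phenyl]-2,3-dihydro-1-benzofuran-5-ol | Oc1cc(OCc2ccccc2)c2c(c1)[C@@H](c1cc(OCc3ccccc3)cc(OCc3ccccc3)c1)[C@H](c1ccc(OCc3ccccc3)cc1)O2 | intermediate
6 | 5-triflate of 5 | O=S(=O)(Oc1cc(OCc2ccccc2)c2c(c1)[C@@H](c1cc(OCc3ccccc3)cc(OCc3ccccc3)c1)[C@H](c1ccc(OCc3ccccc3)cc1)O2)C(F)(F)F | intermediate
7 | 5-(pinacolboryl) analogue of 5 | CC1(C)OB(c2cc(OCc3ccccc3)c3c(c2)[C@@H](c2cc(OCc4ccccc4)cc(OCc4ccccc4)c2)[C@H](c2ccc(OCc4ccccc4)cc2)O3)OC1(C)C | intermediate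
8 | 3,5-bis(benzyloxy)phenylacetic acid | OC(=O)Cc1cc(OCc2ccccc2)cc(OCc2ccccc2)c1 | starting material
9 | [3,5-bis(benzyloxy)-2-bromophenyl]acetic acid | OC(=O)Cc1cc(OCc2ccccc2)cc(OCc2ccccc2)c1Br | intermediate
10 | pentafluorophenyl [3,5-bis(benzyloxy)-2-bromophenyl]acetate | O=C(Cc1cc(OCc2ccccc2)cc(OCc2ccccc2)c1Br)Oc1c(F)c(F)c(F)c(F)c1F | intermediate
11 | 3,5-bis(benzyloxy)benzaldehyde | O=Cc1cc(OCc2ccccc2)cc(OCc2ccccc2)c1 | starting material
12 | ethyl (E)-3-[3,5-bis(benzyloxy)phenyl]prop-2-enoate | CCOC(=O)/C=C/c1cc(OCc2ccccc2)cc(OCc2ccccc2)c1 | intermediate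
13 | (E)-3-[3,5-bis(benzyloxy)phenyl]prop-2-en-1-ol | OC/C=C/c1cc(OCc2ccccc2)cc(OCc2ccccc2)c1 | intermediate
14 | tert-butyl (E)-3-[3,5-bis(benzyloxy)phenyl]prop-2-en-1-yl carbonate | CC(C)(C)OC(=O)OC/C=C/c1cc(OCc2ccccc2)cc(OCc2ccccc2)c1 | intermediate
15 | pentafluorophenyl (2S,3R)-2-[3,5-bis(benzyloxy)-2-bromophenyl]-3-[3,5-bis(benzyloxy)phenyl]pent-4-enoate | O=C(Oc1c(F)c(F)c(F)c(F)c1F)[C@H](c1cc(OCc2ccccc2)cc(OCc2ccccc2)c1Br)[C@H](c1cc(OCc2ccccc2)cc(OCc2ccccc2)c1)C=C | intermediate
16 | (2S,3R)-N-methoxy-N-methyl-2-[3,5-bis(benzyloxy)-2-bromophenyl]-3-[3,5-bis(benzyloxy)phenyl]pent-4-enamide | CON(C)C(=O)[C@H](c1cc(OCc2ccccc2)cc(OCc2ccccc2)c1Br)[C@H](c1cc(OCc2ccccc2)cc(OCc2ccccc2)c1)C=C | intermediate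
17 | (2S,3R)-1-[4-(benzyloxy)phenyl]-2-[3,5-bis(benzyloxy)-2-bromophenyl]-3-[3,5-bis(benzyloxy)phenyl]pent-4-en-1-one | O=C(c1ccc(OCc2ccccc2)cc1)[C@H](c1cc(OCc2ccccc2)cc(OCc2ccccc2)c1Br)[C@H](c1cc(OCc2ccccc2)cc(OCc2ccccc2)c1)C=C | intermediate
18 | (1R,2S,3R)-1-[4-(benzyloxy)phenyl]-2-[3,5-bis(benzyloxy)-2-bromophenyl]-3-[3,5-bis(benzyloxy)phenyl]pent-4-en-1-ol | O[C@@H](c1ccc(OCc2ccccc2)cc1)[C@H](c1cc(OCc2ccccc2)cc(OCc2ccccc2)c1Br)[C@H](c1cc(OCc2ccccc2)cc(OCc2ccccc2)c1)C=C | intermediate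
19 | (3R,4S,5R)-5-[4-(benzyloxy)phenyl]-3-[3,5-bis(benzyloxy)phenyl]-4-[3,5-bis(benzyloxy)-2-bromophenyl]oxolan-2-ol (anomers) | Brc1c(OCc2ccccc2)cc(OCc2ccccc2)cc1[C@@H]1[C@H](c2cc(OCc3ccccc3)cc(OCc3ccccc3)c2)C(O)O[C@H]1c1ccc(OCc2ccccc2)cc1 | intermediate
20 | (3R,4S,5R)-5-[4-(benzyloxy)phenyl]-3-[3,5-bis(benzyloxy)phenyl]-4-[3,5-bis(benzyloxy)-2-bromophenyl]-2-methoxyoxolane (anomers) | Brc1c(OCc2ccccc2)cc(OCc2ccccc2)cc1[C@@H]1[C@H](c2cc(OCc3ccccc3)cc(OCc3ccccc3)c2)C(OC)O[C@H]1c1ccc(OCc2ccccc2)cc1 | intermediate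
21 | (2S,3R,4S,5R)-2,5-bis[4-(benzyloxy)phenyl]-3-[3,5-bis(benzyloxy)phenyl]-4-[3,5-bis(benzyloxy)-2-bromophenyl]oxolane (2,3-trans, 3,4-cis, 4,5-trans) | Brc1c(OCc2ccccc2)cc(OCc2ccccc2)cc1[C@@H]1[C@H](c2cc(OCc3ccccc3)cc(OCc3ccccc3)c2)[C@@H](c2ccc(OCc3ccccc3)cc2)O[C@H]1c1ccc(OCc2ccccc2)cc1 | intermediate
22 | aryllithium: 21 with Li in place of Br | [Li]c1c(OCc2ccccc2)cc(OCc2ccccc2)cc1[C@@H]1[C@H](c2cc(OCc3ccccc3)cc(OCc3ccccc3)c2)[C@@H](c2ccc(OCc3ccccc3)cc2)O[C@H]1c1ccc(OCc2ccccc2)cc1 | intermediate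
23 | nitroalkene: 21 with (E)-2-nitroethenyl in place of Br | [O-][N+](=O)/C=C/c1c(OCc2ccccc2)cc(OCc2ccccc2)cc1[C@@H]1[C@H](c2cc(OCc3ccccc3)cc(OCc3ccccc3)c2)[C@@H](c2ccc(OCc3ccccc3)cc2)O[C@H]1c1ccc(OCc2ccccc2)cc1 | intermediate
24 | nitroalkane: 21 with (1S)-2-nitro-1-(ring B aryl)ethyl in place of Br | [O-][N+](=O)C[C@@H](c4cc(OCc5ccccc5)c5c(c4)[C@@H](c4cc(OCc6ccccc6)cc(OCc6ccccc6)c4)[C@H](c4ccc(OCc6ccccc6)cc4)O5)c1c(OCc2ccccc2)cc(OCc2ccccc2)cc1[C@@H]1[C@H](c2cc(OCc3ccccc3)cc(OCc3ccccc3)c2)[C@@H](c2ccc(OCc3ccccc3)cc2)O[C@H]1c1ccc(OCc2ccccc2)cc1 | intermediate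
25 | sodium nitronate of 24 | [Na+].[O-][N+]([O-])=C[C@@H](c4cc(OCc5ccccc5)c5c(c4)[C@@H](c4cc(OCc6ccccc6)cc(OCc6ccccc6)c4)[C@H](c4ccc(OCc6ccccc6)cc4)O5)c1c(OCc2ccccc2)cc(OCc2ccccc2)cc1[C@@H]1[C@H](c2cc(OCc3ccccc3)cc(OCc3ccccc3)c2)[C@@H](c2ccc(OCc3ccccc3)cc2)O[C@H]1c1ccc(OCc2ccccc2)cc1 | intermediate
26 | aldehyde: 21 with (1S)-2-oxo-1-(ring B aryl)ethyl in place of Br | O=C[C@@H](c4cc(OCc5ccccc5)c5c(c4)[C@@H](c4cc(OCc6ccccc6)cc(OCc6ccccc6)c4)[C@H](c4ccc(OCc6ccccc6)cc4)O5)c1c(OCc2ccccc2)cc(OCc2ccccc2)cc1[C@@H]1[C@H](c2cc(OCc3ccccc3)cc(OCc3ccccc3)c2)[C@@H](c2ccc(OCc3ccccc3)cc2)O[C@H]1c1ccc(OCc2ccccc2)cc1 | intermediate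
27 | carbinol: 21 with (1S)-2-[4-(benzyloxy)phenyl]-2-hydroxy-1-(ring B aryl)ethyl in place of Br (both epimers at C2(A)) | OC(c1ccc(OCc2ccccc2)cc1)[C@@H](c4cc(OCc5ccccc5)c5c(c4)[C@@H](c4cc(OCc6ccccc6)cc(OCc6ccccc6)c4)[C@H](c4ccc(OCc6ccccc6)cc4)O5)c1c(OCc2ccccc2)cc(OCc2ccccc2)cc1[C@@H]1[C@H](c2cc(OCc3ccccc3)cc(OCc3ccccc3)c2)[C@@H](c2ccc(OCc3ccccc3)cc2)O[C@H]1c1ccc(OCc2ccccc2)cc1 | intermediate
28 | polyphenol carbinol: 27 without its eleven benzyl groups | OC(c1ccc(O)cc1)[C@@H](c4cc(O)c5c(c4)[C@@H](c4cc(O)cc(O)c4)[C@H](c4ccc(O)cc4)O5)c1c(O)cc(O)cc1[C@@H]1[C@H](c2cc(O)cc(O)c2)[C@@H](c2ccc(O)cc2)O[C@H]1c1ccc(O)cc1 | intermediate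
29 | target | Oc1ccc([C@H]2Oc3cc(O)cc([C@@H]4[C@H](c5cc(O)cc(O)c5)[C@@H](c5ccc(O)cc5)O[C@H]4c4ccc(O)cc4)c3[C@@H]2c2cc(O)c3c(c2)[C@@H](c2cc(O)cc(O)c2)[C@H](c2ccc(O)cc2)O3)cc1 | target

**Step count**

Total: 20 steps. Longest linear sequence: 13 steps (steps 8–20).

**Steps most likely to fail**

1. Step 3 (proposed new method). The stilbene may attack the quinone CH that chelation-type activation favours (C5) or the CH next to the benzyloxy group; the resorcinol ring may alkylate the quinone instead of the alkene; face selection by the acid may be poor. The fallback uses the known oxidative phenol–alkene [3+2] cycloaddition of 4-alkoxyphenols, in which the phenol oxygen and its only free ortho carbon fix the regiochemistry. It sets out from quinone 4 and stilbene 2 and comes back at phenol 5. Quinone 4 is reduced (Na2S2O4) to 2-(benzyloxy)benzene-1,4-diol F1, which is allylated at the less hindered 4-oxygen (allyl bromide, K2CO3) to 4-(allyloxy)-2-(benzyloxy)phenol F2. Oxidation of F2 with PhI(OAc)2 in (CF3)2CHOH in the presence of 2 should give the racemic trans 5-allyloxy dihydrobenzofuran F3. Deallylation (Pd(PPh3)4, morpholine) gives racemic 5, and chromatography on a chiral stationary phase removes the (2S,3S)-enantiomer F4 and returns 5.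

2. Step 17. Insertion at a β-carbon flanked by two ortho substituents may be slow, so that protodeboronation of 7 wins, and the twisted aryl group may erode face selection. The fallback forms the C3(A)–B5 bond by palladium enolate arylation. It sets out from bromide 21 and triflate 6 and comes back at carbinol 27; steps 5 and 16–19 are then not needed. α-Arylation of 1-[4-(benzyloxy)phenyl]ethanone with 21 (Pd2(dba)3, XPhos, NaOt-Bu) gives deoxybenzoin F5. A second enolate arylation with 6 (Pd(OAc)2, P(t-Bu)3, NaOt-Bu) gives triarylethanone F6. Transfer hydrogenation with RuCl(p-cymene)(TsDPEN) in HCO2H/Et3N, under which the acidic hydrogen on C3(A) epimerises (dynamic kinetic resolution, ligand enantiomer chosen for the S configuration at C3(A)), should give 27.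

3. Step 20. Hydrogenolysis may also cleave the free benzylic hydroxyl on C2(A) or a ring benzylic C–O bond, and the acid may epimerise or open ring T in the free polyphenol. The fallback closes the furan ring before deprotection. It sets out from 27 and comes back at 29. BF3·OEt2 with pentamethylbenzene at −78 °C ionises the hydroxyl on C2(A), and the benzyl ether oxygen on C7a(A) closes the ring with loss of its benzyl group (debenzylative cycloetherification) to give the decabenzyl derivative of the target, F7. Its ten aryl benzyl ethers are then removed by hydrogenolysis (H2, Pd/C) with no free benzylic carbinol present.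

**Further compounds**

F1 | step 3 | 2-(benzyloxy)benzene-1,4-diol | Oc1ccc(O)c(OCc2ccccc2)c1
F2 | step 3 | 4-(allyloxy)-2-(benzyloxy)phenol | C=CCOc1ccc(O)c(OCc2ccccc2)c1
F3 | step 3 | racemic trans-5-(allyloxy)-7-(benzyloxy)-2-[4-(benzyloxy)phenyl]-3-[3,5-bis(benzyloxy)phenyl]-2,3-dihydro-1-benzofuran (drawn as the 2R,3R enantiomer) | C=CCOc1cc(OCc2ccccc2)c2c(c1)[C@@H](c1cc(OCc3ccccc3)cc(OCc3ccccc3)c1)[C@H](c1ccc(OCc3ccccc3)cc1)O2
F4 | step 3 | (2S,3S)-enantiomer of phenol 5 | Oc1cc(OCc2ccccc2)c2c(c1)[C@H](c1cc(OCc3ccccc3)cc(OCc3ccccc3)c1)[C@@H](c1ccc(OCc3ccccc3)cc1)O2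
F5 | step 17 | deoxybenzoin: 21 with 2-[4-(benzyloxy)phenyl]-2-oxoethyl in place of Br | O=C(Cc1c(OCc2ccccc2)cc(OCc2ccccc2)cc1[C@@H]1[C@H](c2cc(OCc3ccccc3)cc(OCc3ccccc3)c2)[C@@H](c2ccc(OCc3ccccc3)cc2)O[C@H]1c1ccc(OCc2ccccc2)cc1)c1ccc(OCc2ccccc2)cc1
F6 | step 17 | triarylethanone: F5 with the ring B aryl group on the α-carbon (both epimers at C3(A)) | O=C(C(c4cc(OCc5ccccc5)c5c(c4)[C@@H](c4cc(OCc6ccccc6)cc(OCc6ccccc6)c4)[C@H](c4ccc(OCc6ccccc6)cc4)O5)c1c(OCc2ccccc2)cc(OCc2ccccc2)cc1[C@@H]1[C@H](c2cc(OCc3ccccc3)cc(OCc3ccccc3)c2)[C@@H](c2ccc(OCc3ccccc3)cc2)O[C@H]1c1ccc(OCc2ccccc2)cc1)c1ccc(OCc2ccccc2)cc1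
F7 | step 20 | decabenzyl derivative of the target | c6ccccc6COc1ccc([C@H]2Oc3cc(OCc6ccccc6)cc([C@@H]4[C@H](c5cc(OCc6ccccc6)cc(OCc6ccccc6)c5)[C@@H](c5ccc(OCc6ccccc6)cc5)O[C@H]4c4ccc(OCc6ccccc6)cc4)c3[C@@H]2c2cc(OCc6ccccc6)c3c(c2)[C@@H](c2cc(OCc6ccccc6)cc(OCc6ccccc6)c2)[C@H](c2ccc(OCc6ccccc6)cc2)O3)cc1
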